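**Retrosynthetic overview**

1. Target 38 ⇐ keto-butenolide 28 by a functional-group endgame: O8 acylation with acid 8 (retention), O13 acetylation, C3 carbinol → ketone, and the trans-4,5-epoxide from a 4,5-cis-diol (closure with inversion at C5).
2. The ten-membered carbocycle (C1–C10) of 28 ⇐ the six-membered carbocycle (C1–C6) of 25 by an anionic oxy-Cope ring expansion that makes C8–C9 and cleaves a temporary C1–C6 bond.
3. Enabling feature: the C1 ketone lies two atoms from C9 (C9–C10–C1=O), and C8 sits on the butenolide β-carbon C7 next to the lactone γ-carbon C6. With the butenolide ring (O–C6–C7–C11–C12) written as its 2-oxyfuran tautomer (C6=C7, C11=C12), the target contains the retron of a 3-oxy-1,5-diene C9=C10–C1(O)–C6–C7=C8; the spiro centre C6 is sacrificed and hands its chirality to C8.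
4. 25 ⇐ cyclohexanone 18 + dibromosilepine 4 (spiro-butenolide by two Br/Li exchanges and CO2), then isopropenyl addition at C1 and soft enolisation; 18 ⇐ quinone monoketal 10 (asymmetric β-borylation, CBS reduction, OsO4).
5. Ring order: carbocycle C1–C6 (from arene 9) → spiro-butenolide with its seven-membered silylene tether (step 14) → ten-membered ring by ring expansion (step 18, six-membered ring consumed) → epoxide (step 20).

Key step: step 18

Assumption: 6S and 10S, both epimerisable in 28 (furanolate and ketone enolate), are taken as the thermodynamically preferred configurations of the ten-membered ring; germacrane numbering (C1–C15) is used for all intermediates from 10 onward.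

**Route**

Step 1
Reactants: 1 mucobromic acid
Product: 2 3,4-dibromofuran-2(5H)-one
Conditions: NaBH4, MeOH, 0 °C; then 2 M HCl
Reagents that add atoms: none
Why: Borohydride reduction of the open-chain aldehyde tautomer and acid relactonisation (hemiacylal-to-lactone reduction) keep the cis-dibromoalkene inside the ring.

Step 2
Reactants: 2 3,4-dibromofuran-2(5H)-one
Product: 3 (Z)-2,3-dibromobut-2-ene-1,4-diol
Conditions: iBu2AlH (3 equiv), CH2Cl2, −78 → 0 °C; aq. potassium sodium tartrate
Reagents that add atoms: none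
Why: Aluminium hydride reduction of the lactone to the diol leaves the vinylic bromides untouched at low temperature, and the Z geometry is inherited from the ring.

Step 3
Reactants: 3 (Z)-2,3-dibromobut-2-ene-1,4-diol
Product: 4 5,6-dibromo-2,2-di-tert-butyl-4,7-dihydro-1,3,2-dioxasilepine
Conditions: tBu2Si(OTf)2, 2,6-lutidine, CH2Cl2, 0 °C
Reagents that add atoms: di-tert-butylsilyl bis(trifluoromethanesulfonate), CC(C)(C)[Si](OS(=O)(=O)C(F)(F)F)(OS(=O)(=O)C(F)(F)F)C(C)(C)C
Why: Silylene protection of a cis-1,4-diol gives the seven-membered tether that later fixes the enol-ether geometry at C8 and survives organolithiums.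

Step 4
Reactants: 5 4-methylfuran-2(5H)-one
Product: 6 sodium (Z)-4-hydroxy-3-methylbut-2-enoate
Conditions: NaOH (1.0 equiv), H2O/THF, 0 °C → rt; freeze-dry
Reagents that add atoms: sodium hydroxide, [Na+].[OH-]
Why: Saponification of the butenolide gives the Z-hydroxy acid, its geometry guaranteed by the ring, and keeping it as the sodium salt prevents relactonisation.

Step 5
Reactants: 6 sodium (Z)-4-hydroxy-3-methylbut-2-enoate
Product: 8 (Z)-3-methyl-4-(triethylsilyloxy)but-2-enoic acid, via bis-silyl derivative 7 (not isolated)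
Conditions: Et3SiCl (2.2 equiv), imidazole, DMF, 0 °C; then K2CO3 (0.2 equiv), MeOH/H2O, 0 °C; extraction at pH 5
Reagents that add atoms: chlorotriethylsilane, CC[Si](Cl)(CC)CC
Why: Silylation of both oxygens followed by selective solvolysis of the far more labile silyl ester leaves the silyl ether, which blocks lactonisation of the Z-acid.

Step 6
Reactants: 9 4-methoxy-2-methylphenol
Product: 10 4,4-dimethoxy-2-methylcyclohexa-2,5-dien-1-one
Conditions: PhI(OAc)2, MeOH, 0 °C
Reagents that add atoms: methanol, CO
Why: Hypervalent-iodine oxidative dearomatisation of a para-methoxyphenol in methanol gives the quinone monoketal, masking the future C6 ketone.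

Step 7
Reactants: 10 4,4-dimethoxy-2-methylcyclohexa-2,5-dien-1-one
Product: 12 (5S)-5-hydroxy-4,4-dimethoxy-2-methylcyclohex-2-en-1-one, via boronate 11 (not isolated)
Conditions: CuCl (5 mol %), NaOtBu (10 mol %), 1-[2-(diphenylphosphino)ferrocenyl]ethyldicyclohexylphosphine (Josiphos, 6 mol %; the antipode that gives 5S is used), B2pin2 (1.1 equiv), MeOH, THF, 0 °C; then NaBO3·4H2O, THF/H2O, rt
Reagents that add atoms: sodium perborate, [Na+].[O-]OB=O
Why: Copper-catalysed asymmetric conjugate borylation should attack the unsubstituted enone arm (the α-methyl arm is slower), the chiral bisphosphine setting the temporary C1 centre, and perborate oxidation replaces boron by oxygen with retention.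

Step 8
Reactants: 12 (5S)-5-hydroxy-4,4-dimethoxy-2-methylcyclohex-2-en-1-one
Product: 13 (5S)-4,4-dimethoxy-2-methyl-5-(triethylsilyloxy)cyclohex-2-en-1-one
Conditions: Et3SiCl, imidazole, DMF, 0 °C
Reagents that add atoms: chlorotriethylsilane, CC[Si](Cl)(CC)CC
Why: Silyl ether formation under weakly basic conditions protects the β-hydroxy ketone before it can dehydrate.

Step 9
Reactants: 13 (5S)-4,4-dimethoxy-2-methyl-5-(triethylsilyloxy)cyclohex-2-en-1-one
Product: 14 (1S,5S)-4,4-dimethoxy-2-methyl-5-(triethylsilyloxy)cyclohex-2-en-1-ol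
Conditions: (R)-2-methyl-CBS-oxazaborolidine (20 mol %), BH3·SMe2, THF, −30 °C; MeOH quench
Reagents that add atoms: none
Why: Corey–Bakshi–Shibata 1,2-reduction with the α-methylalkenyl arm as the large group should give the 1S carbinol (C3 of the target), trans to the silyloxy group, under reagent control.

Step 10
Reactants: 14 (1S,5S)-4,4-dimethoxy-2-methyl-5-(triethylsilyloxy)cyclohex-2-en-1-ol
Product: 15 4-methoxybenzyl ether of 14
Conditions: NaH, 4-MeOC6H4CH2Cl, Bu4NI (cat.), DMF, 0 °C
Reagents that add atoms: 4-methoxybenzyl chloride, COc1ccc(CCl)cc1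
Why: Williamson etherification installs the group that carries O3 to the end, and the trans-1,3 arrangement of the two oxygens keeps the silyl group from migrating.

Step 11
Reactants: 15 4-methoxybenzyl ether of 14
Product: 16 (4S,6S)-4-[(4-methoxybenzyl)oxy]-3-methyl-6-(triethylsilyloxy)cyclohex-2-en-1-one
Conditions: 10% aq. oxalic acid on SiO2, CH2Cl2, rt
Reagents that add atoms: water, O
Why: Mild acid hydrolysis of the dimethyl ketal runs through an allyl-stabilised oxocarbenium ion and should spare the silyl and benzyl ethers, and it is done now because the ketal would be much harder to open once flanked by two oxygenated carbons.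

Step 12
Reactants: 16 (4S,6S)-4-[(4-methoxybenzyl)oxy]-3-methyl-6-(triethylsilyloxy)cyclohex-2-en-1-one
Product: 17 (2R,3S,4S,6S)-2,3-dihydroxy-4-[(4-methoxybenzyl)oxy]-3-methyl-6-(triethylsilyloxy)cyclohexan-1-one
Conditions: OsO4 (5 mol %), N-methylmorpholine N-oxide, citric acid, tBuOH/H2O, rt
Reagents that add atoms: N-methylmorpholine N-oxide, C[N+]1([O-])CCOCC1; water, O
Why: Upjohn dihydroxylation (citric-acid variant for electron-poor alkenes) should add OsO4 anti to the allylic benzyloxy group, held pseudoaxial by allylic strain with the methyl group (Kishi model), giving the 4,5-cis-diol trans to O3.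

Step 13
Reactants: 17 (2R,3S,4S,6S)-2,3-dihydroxy-4-[(4-methoxybenzyl)oxy]-3-methyl-6-(triethylsilyloxy)cyclohexan-1-one
Product: 18 acetonide ketone (2,3-O-isopropylidene derivative of 17)
Conditions: 2-methoxypropene, pyridinium p-toluenesulfonate (cat.), CH2Cl2, 0 °C
Reagents that add atoms: 2-methoxypropene, COC(C)=C
Why: Kinetic acetonide formation on the cis-diol removes the retro-aldol-prone β-hydroxy ketone and creates the cis-fused bicycle that directs the next addition.

Step 14
Reactants: 4 5,6-dibromo-2,2-di-tert-butyl-4,7-dihydro-1,3,2-dioxasilepine; 18 acetonide ketone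
Product: 22 spirobutenolide alcohol (lactone oxygen on C6 cis to O5 and O4 and to the C1 hydroxyl), via vinyllithium 19 (not isolated), via bromo alkoxide 20 (not isolated), via silyl ether lactone 21 (not isolated)
Conditions: 4, tBuLi (2.0 equiv), THF, −78 °C; 18, −78 °C; tBuLi (2.2 equiv), −78 °C; CO2, −78 → 0 °C; then AcOH/THF/H2O (3:1:1), rt
Reagents that add atoms: carbon dioxide, O=C=O
Why: Sequential bromine–lithium exchange: vinyllithium 19 should add to the ketone by equatorial attack anti to the acetonide and to both equatorial α-oxygens (the axial O4 blocks the other face), which sets the spiro carbon C6; the second exchange and carboxylation give a Z-γ-hydroxy acid that lactonises on the acidic work-up, which also removes the triethylsilyl group.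

Step 15
Reactants: 22 spirobutenolide alcohol
Product: 23 spirobutenolide C1 ketone
Conditions: Dess–Martin periodinane, NaHCO3, CH2Cl2, 0 °C → rt
Reagents that add atoms: none
Why: Dess–Martin oxidation of the hindered secondary alcohol is neutral and should leave the benzyl ether, acetonide, silylene and butenolide alone.

Step 16
Reactants: 23 spirobutenolide C1 ketone
Product: 24 tertiary isopropenyl carbinol (isopropenyl cis to the lactone oxygen)
Conditions: CH2=C(CH3)MgBr, CeCl3, THF, −78 °C
Reagents that add atoms: isopropenylmagnesium bromide, CC(=C)[Mg]Br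
Why: Organocerium 1,2-addition is weakly basic (no enolisation or β-elimination of O3) and prefers the ketone over the conjugated lactone; attack is expected trans to C7, and the C1 configuration is erased in step 18 in any case.

Step 17
Reactants: 24 tertiary isopropenyl carbinol
Product: 25 triisopropylsilyl dienol ether (C11=C12–OSi and exocyclic (E)-C7=C8)
Conditions: iPr3SiOTf (1.3 equiv), Et3N, CH2Cl2, −20 → 0 °C; used crude
Reagents that add atoms: triisopropylsilyl trifluoromethanesulfonate, CC(C)[Si](C(C)C)(C(C)C)OS(=O)(=O)C(F)(F)F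
Why: Soft enolisation of the butenolide can only remove a C8 hydrogen (C6 is quaternary), the bulky triflate should not silylate the hindered tertiary alcohol, and the seven-membered silylene forces O8 cis to C11 in the new C7=C8 bond.

Step 18
Reactants: 25 triisopropylsilyl dienol ether
Product: 28 ring-expanded keto-butenolide (3S,4R,5S,6S,8S,10S), via potassium alkoxide 26 (not isolated), via furan enolate 27 (not isolated)
Conditions: KH (1.2 equiv), 18-crown-6, THF, 0 → 25 °C; AcOH, −78 °C; then 1 M HCl/THF, 0 °C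
Reagents that add atoms: none
Why: Deprotonation gives alkoxide 26, in which the C1–C6 bond is flanked by the isopropenyl group (C10=C9) and the exocyclic C7=C8 dienol-ether bond, and a charge-accelerated [3,3] shift forms C8–C9 while breaking C1–C6; the closest known reaction type is the anionic oxy-Cope ring expansion of 1,2-dialkenylcyclohexanols to cyclodec-5-enones. The ten-membered carbocycle is closed by ring expansion through a six-centre boat- or chair-like array (no other ring is made; the lactone ring merely becomes an aromatic 2-silyloxyfuran as C6=C7 forms, which adds driving force to enolate formation). C8 is set by suprafacial transfer of chirality from the spiro carbon C6: C9 can only reach the face of C8 on which C1 stands, and the silylene holds O8 cis to C11, which together should give 8S whichever C1 epimer or transition-state shape is used. C10 is set by C-protonation of enolate 27 with acetic acid from the outer face of the ring, and C6 by acid hydrolysis of the silyloxyfuran, which protonates the vinylogous position C6 and returns the conjugated butenolide; both centres stay epimerisable toward the more stable ring diastereomer. The step needs the [3,3] path to win over retro-aldol-type fragmentation, a [1,3] shift and Cope paths through ring bonds; this is secured by holding the lactone as a neutral silyl ketene acetal (no acidic C–H, poor carbanion leaving group) and by the freely rotating exocyclic isopropenyl group, whereas ring bonds lie in the nodal plane of their neighbouring π bonds.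

Step 19
Reactants: 28 ring-expanded keto-butenolide
Product: 29 4,5-diol (3S,4S,5S,6S,8S,10S)
Conditions: AcOH/H2O (4:1), 45 °C
Reagents that add atoms: none
Why: Acid hydrolysis of the isopropylidene acetal should be tolerated by the benzyl ether and the hindered di-tert-butylsilylene.

Step 20
Reactants: 29 4,5-diol
Product: 31 trans-4,5-epoxide (3S,4R,5R,6S,8S,10S), via mesylate 30 (not isolated)
Conditions: MeSO2Cl, Et3N, CH2Cl2, −20 °C; then DBU, 0 °C → rt
Reagents that add atoms: none
Why: Selective sulfonylation of the secondary C5 hydroxyl and 3-exo-tet Williamson closure by the tertiary C4 oxygen with inversion at C5 turn the cis-diol of the former cyclohexane into the trans-epoxide (C4 retained, C5 becomes R), a geometry no cyclohexene oxide could have delivered.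

Step 21
Reactants: 31 trans-4,5-epoxide
Product: 32 8,13-diol (3S,4R,5R,6S,8S,10S)
Conditions: Bu4NF, AcOH, THF, 0 °C
Reagents that add atoms: none
Why: Buffered fluoride cleaves the silylene without base-mediated damage to the epoxide or the butenolide.

Step 22
Reactants: 32 8,13-diol
Product: 33 13-acetate
Conditions: AcCl (1.05 equiv), 2,4,6-collidine, CH2Cl2, −78 °C
Reagents that add atoms: acetyl chloride, CC(Cl)=O
Why: Acylation with acetyl chloride and collidine at low temperature is selective for the primary allylic hydroxyl over the secondary C8 hydroxyl.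

Step 23
Reactants: 33 13-acetate; 8 (Z)-3-methyl-4-(triethylsilyloxy)but-2-enoic acid
Product: 35 8-O-acyl ester, via mixed anhydride 34 (not isolated)
Conditions: 8, 2,4,6-Cl3C6H2COCl, Et3N, toluene, rt; then 33, DMAP, rt
Reagents that add atoms: none
Why: Yamaguchi esterification acylates O8 with retention (the hydroxyl reacts through its open form even if it rests as the C1 hemiketal), and the β,β-disubstituted Z-enoate should resist isomerisation.

Step 24
Reactants: 35 8-O-acyl ester
Product: 36 3-hydroxy compound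
Conditions: DDQ, CH2Cl2/pH 7 buffer, 0 °C
Reagents that add atoms: none
Why: Oxidative cleavage of the 4-methoxybenzyl ether is neutral and orthogonal to the silyl ether, acetate, epoxide and butenolide.

Step 25
Reactants: 36 3-hydroxy compound
Product: 37 1,3-diketone (side-chain silyl ether of the target)
Conditions: Dess–Martin periodinane (1.2 equiv), NaHCO3, CH2Cl2, 0 °C
Reagents that add atoms: none
Why: Dess–Martin oxidation converts the β-hydroxy ketone into the 1,3-diketone under buffered neutral conditions that the adjacent epoxide should tolerate.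

Step 26
Reactants: 37 1,3-diketone
Product: 38 target
Conditions: AcOH/THF/H2O (3:1:1), 0 °C → rt
Reagents that add atoms: none
Why: Mild acidic solvolysis removes the primary allylic triethylsilyl ether without base, which the epoxy-diketone and the Z-hydroxy enoate would not survive.

**Compound list**

1 | mucobromic acid (3,4-dibromo-5-hydroxyfuran-2(5H)-one) | OC1OC(=O)C(Br)=C1Br | starting material
2 | 3,4-dibromofuran-2(5H)-one | O=C1OCC(Br)=C1Br | intermediate
3 | (Z)-2,3-dibromobut-2-ene-1,4-diol | OC/C(Br)=C(Br)\CO | intermediate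
4 | 5,6-dibromo-2,2-di-tert-butyl-4,7-dihydro-1,3,2-dioxasilepine | CC(C)(C)[Si]1(C(C)(C)C)OCC(Br)=C(Br)CO1 | intermediate
5 | 4-methylfuran-2(5H)-one | CC1=CC(=O)OC1 | starting material
6 | sodium (Z)-4-hydroxy-3-methylbut-2-enoate | [Na+].[O-]C(=O)/C=C(/C)CO | intermediate
7 | triethylsilyl (Z)-3-methyl-4-(triethylsilyloxy)but-2-enoate | CC[Si](CC)(CC)OC/C(C)=C\C(=O)O[Si](CC)(CC)CC | intermediate
8 | (Z)-3-methyl-4-(triethylsilyloxy)but-2-enoic acid | CC[Si](CC)(CC)OC/C(C)=C\C(O)=O | intermediate
9 | 4-methoxy-2-methylphenol | COc1ccc(O)c(C)c1 | starting material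
10 | 4,4-dimethoxy-2-methylcyclohexa-2,5-dien-1-one | COC1(OC)C=CC(=O)C(C)=C1 | intermediate
11 | (5S)-4,4-dimethoxy-2-methyl-5-(4,4,5,5-tetramethyl-1,3,2-dioxaborolan-2-yl)cyclohex-2-en-1-one | COC1(OC)[C@@H](B2OC(C)(C)C(C)(C)O2)CC(=O)C(C)=C1 | intermediate
12 | (5S)-5-hydroxy-4,4-dimethoxy-2-methylcyclohex-2-en-1-one | COC1(OC)[C@@H](O)CC(=O)C(C)=C1 | intermediate
13 | (5S)-4,4-dimethoxy-2-methyl-5-(triethylsilyloxy)cyclohex-2-en-1-one | COC1(OC)[C@@H](O[Si](CC)(CC)CC)CC(=O)C(C)=C1 | intermediate
14 | (1S,5S)-4,4-dimethoxy-2-methyl-5-(triethylsilyloxy)cyclohex-2-en-1-ol | COC1(OC)[C@@H](O[Si](CC)(CC)CC)C[C@H](O)C(C)=C1 | intermediate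
15 | 4-methoxybenzyl ether of 14 (1S,5S) | COC1(OC)[C@@H](O[Si](CC)(CC)CC)C[C@H](OCc2ccc(OC)cc2)C(C)=C1 | intermediate
16 | (4S,6S)-4-[(4-methoxybenzyl)oxy]-3-methyl-6-(triethylsilyloxy)cyclohex-2-en-1-one | O=C1[C@@H](O[Si](CC)(CC)CC)C[C@H](OCc2ccc(OC)cc2)C(C)=C1 | intermediate
17 | (2R,3S,4S,6S)-2,3-dihydroxy-4-[(4-methoxybenzyl)oxy]-3-methyl-6-(triethylsilyloxy)cyclohexan-1-one | O=C1[C@@H](O[Si](CC)(CC)CC)C[C@H](OCc2ccc(OC)cc2)[C@@](C)(O)[C@H]1O | intermediate
18 | acetonide ketone: 2,3-O-isopropylidene derivative of 17 (C6 ketone; O4 and O5 cis to the C1 silyloxy group, trans to O3) | O=C1[C@@H](O[Si](CC)(CC)CC)C[C@H](OCc3ccc(OC)cc3)[C@@]2(C)OC(C)(C)O[C@@H]12 | intermediate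
19 | (6-bromo-2,2-di-tert-butyl-4,7-dihydro-1,3,2-dioxasilepin-5-yl)lithium | CC(C)(C)[Si]1(C(C)(C)C)OCC([Li])=C(Br)CO1 | intermediate
20 | lithium alkoxide of the 1,2-adduct of 19 to 18 (C6–O cis to O5; C1 triethylsilyl ether) | [Li+].[O-][C@]1([C@@H](O[Si](CC)(CC)CC)C[C@H](OCc4ccc(OC)cc4)[C@@]5(C)OC(C)(C)O[C@@H]15)C2=C(Br)CO[Si](C(C)(C)C)(C(C)(C)C)OC2 | intermediate
21 | C1 triethylsilyl ether of spirobutenolide 22 | O=C1O[C@]2([C@@H](O[Si](CC)(CC)CC)C[C@H](OCc4ccc(OC)cc4)[C@@]5(C)OC(C)(C)O[C@@H]25)C3=C1CO[Si](C(C)(C)C)(C(C)(C)C)OC3 | intermediate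
22 | spirobutenolide alcohol: C6 spiro-fused butenolide whose C7 and C11 carry the CH2O–Si(tBu)2–OCH2 bridge (C8, C13); cyclohexane with C1–OH, C3–O-(4-methoxybenzyl), C4/C5 acetonide; lactone oxygen cis to O5, O4 and C1–OH | O=C1O[C@]2([C@@H](O)C[C@H](OCc4ccc(OC)cc4)[C@@]5(C)OC(C)(C)O[C@@H]25)C3=C1CO[Si](C(C)(C)C)(C(C)(C)C)OC3 | intermediate
23 | C1 ketone of 22 | O=C1O[C@]2(C(=O)C[C@H](OCc4ccc(OC)cc4)[C@@]5(C)OC(C)(C)O[C@@H]25)C3=C1CO[Si](C(C)(C)C)(C(C)(C)C)OC3 | intermediate
24 | tertiary carbinol: C1 bears OH and isopropenyl (isopropenyl cis to the lactone oxygen, trans to C7) | O=C1O[C@]2([C@@](O)(C(C)=C)C[C@H](OCc4ccc(OC)cc4)[C@@]5(C)OC(C)(C)O[C@@H]25)C3=C1CO[Si](C(C)(C)C)(C(C)(C)C)OC3 | intermediate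
25 | 12-O-triisopropylsilyl dienol ether of 24 (C11=C12, exocyclic (E)-C7=C8 with O8 cis to C11) | CC(C)[Si](C(C)C)(C(C)C)OC1=C2CO[Si](C(C)(C)C)(C(C)(C)C)O/C=C2/[C@]3(O1)[C@@](O)(C(C)=C)C[C@H](OCc4ccc(OC)cc4)[C@@]5(C)OC(C)(C)O[C@@H]35 | intermediate
26 | potassium C1 alkoxide of 25 | CC(C)[Si](C(C)C)(C(C)C)OC1=C2CO[Si](C(C)(C)C)(C(C)(C)C)O/C=C2/[C@]3(O1)[C@@]([O-])(C(C)=C)C[C@H](OCc4ccc(OC)cc4)[C@@]5(C)OC(C)(C)O[C@@H]35.[K+] | intermediate
27 | ring-expanded potassium enolate (C1–O−, C1=C10) fused to the 2-(triisopropylsilyloxy)furan (C6=C7, C11=C12); 8S | CC(C)(C)[Si]1(C(C)(C)C)OCc2c3[C@@H](O1)CC(C)=C([O-])C[C@H](OCc5ccc(OC)cc5)[C@@]4(C)OC(C)(C)O[C@H]4c3oc2O[Si](C(C)C)(C(C)C)C(C)C.[K+] | intermediate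
28 | (3S,4R,5S,6S,8S,10S)-8,13-(di-tert-butylsilylenedioxy)-4,5-(isopropylidenedioxy)-3-[(4-methoxybenzyl)oxy]-1-oxogermacr-7(11)-en-12,6-olide | CC(C)(C)[Si]1(C(C)(C)C)OCC2=C3[C@@H](O1)C[C@H](C)C(=O)C[C@H](OCc5ccc(OC)cc5)[C@@]4(C)OC(C)(C)O[C@H]4[C@H]3OC2=O | intermediate
29 | (3S,4S,5S,6S,8S,10S)-8,13-(di-tert-butylsilylenedioxy)-4,5-dihydroxy-3-[(4-methoxybenzyl)oxy]-1-oxogermacr-7(11)-en-12,6-olide | CC(C)(C)[Si]1(C(C)(C)C)OCC2=C3[C@@H](O1)C[C@H](C)C(=O)C[C@H](OCc5ccc(OC)cc5)[C@@](C)(O)[C@@H](O)[C@H]3OC2=O | intermediate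
30 | 5-O-methanesulfonate of 29 | CC(C)(C)[Si]1(C(C)(C)C)OCC2=C3[C@@H](O1)C[C@H](C)C(=O)C[C@H](OCc5ccc(OC)cc5)[C@@](C)(O)[C@@H](OS(C)(=O)=O)[C@H]3OC2=O | intermediate
31 | (3S,4R,5R,6S,8S,10S)-8,13-(di-tert-butylsilylenedioxy)-4,5-epoxy-3-[(4-methoxybenzyl)oxy]-1-oxogermacr-7(11)-en-12,6-olide | CC(C)(C)[Si]1(C(C)(C)C)OCC2=C3[C@@H](O1)C[C@H](C)C(=O)C[C@H](OCc5ccc(OC)cc5)[C@@]4(C)O[C@@H]4[C@H]3OC2=O | intermediate
32 | (3S,4R,5R,6S,8S,10S)-4,5-epoxy-8,13-dihydroxy-3-[(4-methoxybenzyl)oxy]-1-oxogermacr-7(11)-en-12,6-olide | OCC1=C2[C@@H](O)C[C@H](C)C(=O)C[C@H](OCc5ccc(OC)cc5)[C@@]3(C)O[C@@H]3[C@H]2OC1=O | intermediate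
33 | 13-acetate of 32 | CC(=O)OCC1=C2[C@@H](O)C[C@H](C)C(=O)C[C@H](OCc5ccc(OC)cc5)[C@@]3(C)O[C@@H]3[C@H]2OC1=O | intermediate
34 | mixed anhydride of 8 with 2,4,6-trichlorobenzoic acid | CC[Si](CC)(CC)OC/C(C)=C\C(=O)OC(=O)c1c(Cl)cc(Cl)cc1Cl | intermediate
35 | 8-O-[(Z)-3-methyl-4-(triethylsilyloxy)but-2-enoyl] derivative of 33 | CC(=O)OCC1=C2[C@@H](OC(=O)/C=C(/C)CO[Si](CC)(CC)CC)C[C@H](C)C(=O)C[C@H](OCc5ccc(OC)cc5)[C@@]3(C)O[C@@H]3[C@H]2OC1=O | intermediate
36 | 3-hydroxy compound (3S,4R,5R,6S,8S,10S), benzyl ether removed | CC(=O)OCC1=C2[C@@H](OC(=O)/C=C(/C)CO[Si](CC)(CC)CC)C[C@H](C)C(=O)C[C@H](O)[C@@]3(C)O[C@@H]3[C@H]2OC1=O | intermediate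
37 | side-chain O-triethylsilyl ether of the target (4S,5R,6S,8S,10S) | CC(=O)OCC1=C2[C@@H](OC(=O)/C=C(/C)CO[Si](CC)(CC)CC)C[C@H](C)C(=O)CC(=O)[C@@]3(C)O[C@@H]3[C@H]2OC1=O | intermediate
38 | CNP0295642.1: (4S,5R,6S,8S,10S)-13-acetoxy-4,5-epoxy-8-[(Z)-4-hydroxy-3-methylbut-2-enoyloxy]-1,3-dioxogermacr-7(11)-en-12,6-olide | CC(=O)OCC1=C2[C@@H](OC(=O)/C=C(/C)CO)C[C@H](C)C(=O)CC(=O)[C@@]3(C)O[C@@H]3[C@H]2OC1=O | target

**Step count and risks**

Total step count: 26. Longest linear sequence: 21 steps (steps 6–26, from 9); steps 1–3 and 4–5 make the two side fragments.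

Most likely to fail, with fallbacks:

1. Step 18. The alkoxide may break the C1–C6 bond heterolytically instead of in concert, so that the fragments recombine at C6 (a [1,3] shift) or drift apart; the silyl group may move from O12 to the C1 alkoxide; and the two protonations (C10, C6) may show poor facial selectivity. The fallback leaves the anionic manifold. Carbinol 24 would be treated with Me3SiOTf and Et3N (CH2Cl2, 0 °C) to give the bis(trimethylsilyl) compound F1 (C1 silyl ether and C12 silyl dienol ether). F1 would be heated in toluene at 150 °C (sealed tube, base-washed glass) to undergo the neutral siloxy-Cope rearrangement to the ring-expanded bis(trimethylsilyl) compound F2 (C1=C10 silyl enol ether and 2-silyloxyfuran). With no alkoxide present, the fragmentation and silyl-transfer channels are closed. Hydrolysis of F2 with 1 M HCl in THF at 0 °C would bring the route back at compound 28, with equilibration of C6 and C10 by a trace of DBU if needed.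

2. Step 20. Under base the C5 mesylate may eliminate across C5–C6 through the acidic γ-hydrogen of the butenolide (E1cB via the furanolate), or C6 may epimerise, before the tertiary oxygen closes the epoxide. The fallback replaces sulfonate displacement by a neutral redox dehydration: diol 29 would be treated with PPh3 and diisopropyl azodicarboxylate (toluene, 0 °C → rt), so that the secondary C5 oxygen is activated as an oxyphosphonium ion and displaced by the C4 oxygen with inversion. This sets out from 29 and returns directly at epoxide 31; it makes no new compound (F0).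

3. Step 14. The hindered α,α′-dioxygenated ketone may be enolised by the vinyllithium, the second bromine–lithium exchange may be incomplete, or the second vinyllithium may be protonated before carboxylation. The fallback separates the two bond formations. Ketone 18 would be treated with vinyllithium 19 only, and after quenching the bromo alcohol F3 would be isolated. F3 would then be closed by palladium-catalysed carbonylative lactonisation (Pd(PPh3)4, a zerovalent palladium complex, CO 1 atm, Et3N, DMF, 70 °C) to the silyl ether lactone 21. Treatment with AcOH/THF/H2O would return the route at compound 22.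

**Further compounds**

F1 | step 18 | bis(trimethylsilyl) derivative of 24 (C1 trimethylsilyl ether; C12 trimethylsilyl dienol ether with exocyclic (E)-C7=C8) | C[Si](C)(C)OC1=C2CO[Si](C(C)(C)C)(C(C)(C)C)O/C=C2/[C@]3(O1)[C@@](O[Si](C)(C)C)(C(C)=C)C[C@H](OCc4ccc(OC)cc4)[C@@]5(C)OC(C)(C)O[C@@H]35
F2 | step 18 | ring-expanded bis(trimethylsilyl) compound (C1=C10 trimethylsilyl enol ether fused to the 2-trimethylsilyloxyfuran; 8S) | CC(C)(C)[Si]1(C(C)(C)C)OCc2c3[C@@H](O1)CC(C)=C(O[Si](C)(C)C)C[C@H](OCc5ccc(OC)cc5)[C@@]4(C)OC(C)(C)O[C@H]4c3oc2O[Si](C)(C)C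
F0 | step 20 | none | none
F3 | step 14 | bromo alcohol (tertiary C6 carbinol from 19 and 18; C6–OH cis to O5; C1 triethylsilyl ether) | O[C@]1([C@@H](O[Si](CC)(CC)CC)C[C@H](OCc4ccc(OC)cc4)[C@@]5(C)OC(C)(C)O[C@@H]15)C2=C(Br)CO[Si](C(C)(C)C)(C(C)(C)C)OC2
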